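The reading was to be taken at 5.0 min, so I wanted to know how far each flask would have travelled by then.

| flask | substrate | coupling partner | free catalyst | remark | time |
|---|---|---|---|---|---|
| elm | 0.10 M | 0.050 M | 3.4 mM | run made earlier |  |
| ash | 0.10 M | 0.050 M | 15 mM | run made earlier |  |
| blue | 0.10 M | 0.0500 M | 3.0 mM |  | 5.0 min |
| teal | 0.10 M | 0.0500 M | 5.0 mM |  | 5.0 min |
| ochre | 0.10 M | 0.0500 M | 8.0 mM |  | 5.0 min |
| grey | 0.10 M | 0.0500 M | 12 mM |  | 5.0 min |

- elm (time / min: target / %): 0.333: 7.4; 0.833: 16.2; 1.50: 27.3; 2.50: 36.3; 4.00: 43.8
- ash (time / min: target / %): 0.333: 24.6; 0.833: 38.8; 1.50: 43.1; 2.50: 44.7; 4.00: 45.1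

(each reading ± 0.5 percentage points)

- steps under discussion: catalyst intermediate C -> by-product + catalyst intermediate D; coupling partner -> decomposition product; catalyst intermediate B <-> catalyst intermediate C; target + free catalyst <-> isomer of the product + free catalyst; catalyst intermediate D -> free catalyst + target; substrate + catalyst intermediate A <-> catalyst intermediate B; coupling partner <-> dormant form; coupling partner + free catalyst <-> catalyst intermediate A
- "hardly changes" means that all values lie within two and a half points (for a concentration: within two and a half percent of the largest)

1. amount of target at the end, in percent of the substrate charged for blue, teal, ochre, grey, in this order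
2. how that number moves from the first to the last of them (hardly changes / falls all the way / falls, then rises / rises, then falls / rises all the way)

The coupling partner is the limiting reagent, charged at half the substrate, so my first ceiling for target was 50.0% of the substrate charged. I treated the gap to the ceiling as closing exponentially, at a rate proportional to the catalyst. Against that ceiling, the elm run had covered 1.29 e-foldings by 2.50 min. But the ash run stood at 45.1% at 4.00 min, having moved 0.4 percentage points since its previous reading, so I put that value back as the ceiling and went round again. Elm's figure became 1.63.

Multiplying this by the ratio of catalyst times time gave blue 2.88, the e-folding count, the number of e-foldings of the gap closed by the reading. Teal reached 4.81 and grey 11.5. Read through the ceiling, these gave 42.6% for blue, 44.7% for teal and 45.1% for grey.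

Was one number enough? The elm run at 4.00 min should have shown 41.8% but read 43.8%, while the ash run at 0.833 min should have shown 41.0% but read 38.8%. So it was not: the elm reading stood above the count and the ash reading below it. Blue's catalyst times time at its reading was more than elm's at its last reading, so I placed blue near 43.8% and expected the row to hardly change.

The forecast differed from my reckoning. It gave 44%, 47%, 47% and 46%, with the shape rises, then falls, on the ground that “The shortfall instead grows with catalyst”.

The flasks gave 43.6%, 44.8%, 45.0% and 45.0%: the row hardly changes.

    catalyst intermediate C → by-product + catalyst intermediate D (k = 1.16 s⁻¹)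
    coupling partner → decomposition product (k = 4.38 × 10⁻⁶ s⁻¹)
    catalyst intermediate B ⇌ catalyst intermediate C (K = 7.20, k = 1.10 s⁻¹)
    target + free catalyst ⇌ isomer of the product + free catalyst, rate k4*[free catalyst]*[target] forward; the back reaction follows from the equilibrium constant (K = 0.110, k = 7.99 M⁻¹ s⁻¹)
    catalyst intermediate D → free catalyst + target (k = 2.50 s⁻¹)
    substrate + catalyst intermediate A ⇌ catalyst intermediate B (K = 3.40 M⁻¹, k = 11.2 M⁻¹ s⁻¹)
    coupling partner ⇌ dormant form (K = 0.709, k = 0.0167 s⁻¹)
    coupling partner + free catalyst ⇌ catalyst intermediate A (K = 580 M⁻¹, k = 18.8 M⁻¹ s⁻¹)

Blue at 5.00 min held 43.6% target beside 4.78% isomer of the product, and the half-life of target by the forward step into that isomer alone, 0.48 min at blue's charge, was shorter than the reading time. Blue's count of 2.88 gave 42.6% where the flask gave 43.6%, and teal's count of 4.81 gave 44.7% where the flask gave 44.8%.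

The numbers in the tables come from a simulation with constants of no real substance; noise was put on by code.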